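The stirred vessel holds two phases of equal volume, with starting material in the first and reagent in the second.

| setting | red | amber | flask |
|---|---|---|---|
| starting material | 10 mM | 6.7 mM | 10 mM |
| reagent in the second phase | 0.80 equiv | 0.80 equiv | 0.800 equiv |
| remark | the very flask that is asked about, followed so far | run made earlier |  |
| time |  |  | 25 h |
| volume of the second phase over the first |  |  | 1.0 |

| run | time / h | target / % | starting material / % |
|---|---|---|---|
| red | 1.00 | 4 | 98 |
| red | 2.00 | 7 | 95 |
| red | 3.00 | 12 | 91 |
| red | 4.00 | 19 | 82 |
| red | 5.00 | 19 | 81 |
| amber | 4.00 | 11 | 91 |
| amber | 8.00 | 22 | 75 |
| amber | 10.0 | 25 | 76 |
| amber | 15.0 | 32 | 64 |
| amber | 20.0 | 43 | 55 |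

(standard deviation of a reading: 2 percentage points)

- in the second phase: reagent in the second phase; everything else is in the first
- charges count per volume of the first phase; a concentration in a rate is the amount of a species over the volume of its own phase; every rate counts per litre of the first phase
- the earlier runs were read with a standard deviation of 2 percentage points
- the earlier runs hold the two phases in the same ratio of volumes as the flask asked about

- north-west: doubling the transfer coefficient of the reagent in the second phase, all else as stated
- south-east: doubling the amount of reagent in the second phase, all else as stated

- how much target there is at 25 h, in percent of the starting material charged
- the change that raises the amount of target at 25 h, in percent of the starting material charged most ("none" if none brings more than 2 percentage points) (north-west / south-east / none)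
- amount of target at 25 h, in percent of the starting material charged, after north-west

The ledger opens with reagent, the limiting reagent, at 8.00 mM per volume of the first phase. Target and starting material sum to 100% in the last red reading and 98.0% in the last amber one, so each mole of target is entered as one mole of reagent spent. Unspent reagent, the reagent on the books, sits in two entries: second phase and reaction phase. With the passage between them taken as balanced, a constant share stands free, and d[target]/dt = κ[starting material][reagent on the books]. The pair rate is κ times the charged [starting material]. Integrating this law through the last readings gives 0.0604 h⁻¹ from red and, scaled to the charge of 10 mM, 0.0780 h⁻¹ from amber. Their mean, 0.0692 h⁻¹, is the pair rate, a reading that carries the scatter.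

At 25 h this reckoning enters 53.9% target, so 5.39 mM of reagent is spent and 2.61 mM stays on the books. South-east lifts the entry to 82.9%. The transfer coefficient stands nowhere in this reckoning, so north-west enters as no change.

The forecast gives 52%, south-east as best and 56% after north-west, and it reads that the percent rate “scales nearly with concentration”. The ledger's entry stands above its 52%, and the two part on north-west, where the ledger enters no change and the forecast a rise.

The flask gives 54.3%, and 56.7% after north-west, a gain of 2.4 percentage points. The best change is south-east, which gains 30 points.

    reagent in the reaction phase ⇌ reagent in the second phase, rate k1*([reagent in the reaction phase] - [reagent in the second phase]/K1) per volume of the first phase (partition coefficient = 2.75, kL = 0.593 h⁻¹)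
    starting material + reagent in the reaction phase → target (k = 33.8 M⁻¹ h⁻¹)
    starting material → decomposition product (k = 5.45 × 10⁻⁴ h⁻¹)

In the flask, the passage makes reagent in the reaction phase at 0.858 of the rate of its use at 4.85 h, and at 0.786 at 25.0 h. The share of the unspent reagent that stands in the reaction phase of the flask is 18.7% at 2.50 h and 23.2% at 25.0 h. Read back from 54.3%, the pair rate is 0.0706 h⁻¹. The kept 0.0692 h⁻¹ puts target in the same flask read at 40 h at 63.0%, and that flask holds 64.0% target.

The numbers in the tables stem from a simulated flask with constants of no real substance, and the scatter is random.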